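**Plan** (labdane numbering of the carbons)

- Retrosynthesis: the C15 aldehyde and the 7α-hydroxyl go on last. The decalin is cut at C1–C2 and C9–C10 in one operation, back to an open-chain C2 aldehyde. The chain is cut at C9–C11 (Negishi coupling), at C8–C17 (carbocupration) and at C4–C5 (Claisen rearrangement).
- Forward: a Johnson-type Claisen rearrangement joins a glutamic-acid-derived lactone (C2–C4, C18, C19) to an enynol (C1, C5–C10, C20). The alkyne is turned into a (Z)-iodo allylsilane and the (Z)-configured C11–C16 unit is coupled on. Ring A (bond C1–C2) and then ring B (bond C9–C10) close in one flask.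
- Enabling feature: the C2 aldehyde and the CH2 terminus C1 of the isopropenyl group on C5 are the ends of the six-atom chain C2–C3–C4–C5–C10=C1. Attack through C1 closes ring A and leaves a tertiary cation at C10, the future quaternary ring-fusion carbon. The C8=C9 allylsilane then closes ring B around the existing C5–C10 bond and delivers the 8(17)-methylene.
- Stereochemistry: C4 comes from the (S)-lactone (attack trans to its CH2OSi group) and C5 from the chair Claisen of the (E)-alkene. C2, C10 and C9 come from the chair–chair cascade (equatorial OH, trans fusion, equatorial side chain). C7 comes from α-face SeO2 oxidation and 13Z from the ring geometry of a cyclic precursor.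

Key step: step 15

Remark: the four starting materials are taken to be catalogue compounds. The methylation of step 4 may be carried on as an epimer mixture, because that centre becomes trigonal in step 6.

**Route**

Step 1
Reactants: 1 pent-4-yn-1-ol; 2 ethyl 2-(triphenylphosphoranylidene)propanoate
Product: 4 ethyl (2E)-2-methylhept-2-en-6-ynoate, via pent-4-ynal 3 (not isolated)
Conditions: TEMPO (cat.), PhI(OAc)2, CH2Cl2, rt; then 2, rt
Reagents that add atoms: none
Why: Oxidation of the primary alcohol by TEMPO/PhI(OAc)2 and Wittig olefination in the same flask with the stabilized α-methyl ylide should give the (E)-trisubstituted enoate.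

Step 2
Reactants: 4 ethyl (2E)-2-methylhept-2-en-6-ynoate
Product: 5 (2E)-2-methylhept-2-en-6-yn-1-ol
Conditions: i-Bu2AlH, CH2Cl2, −78 °C; aq. potassium sodium tartrate
Reagents that add atoms: none
Why: 1,2-Reduction of the enoate by i-Bu2AlH should give the allylic alcohol and leave the alkyne and the alkene geometry untouched.

Step 3
Reactants: 6 (5S)-5-(hydroxymethyl)oxolan-2-one
Product: 7 (5S)-5-(tert-butyldimethylsilyloxymethyl)oxolan-2-one
Conditions: t-BuMe2SiCl, imidazole, DMF, rt
Reagents that add atoms: tert-butyl(chloro)dimethylsilane, CC(C)(C)[Si](C)(C)Cl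
Why: Standard silylation of the primary alcohol gives a group that will later shield one face of the lactone.

Step 4
Reactants: 7 (5S)-5-(tert-butyldimethylsilyloxymethyl)oxolan-2-one
Product: 8 (3R,5S)-3-methyl-5-(tert-butyldimethylsilyloxymethyl)oxolan-2-one
Conditions: LiN(i-Pr)2, THF, −78 °C; MeI
Reagents that add atoms: iodomethane, CI
Why: Alkylation of the lithium lactone enolate should place the methyl group mainly trans to the silyloxymethyl group, and either epimer serves because this carbon becomes trigonal in step 6.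

Step 5
Reactants: 8 (3R,5S)-3-methyl-5-(tert-butyldimethylsilyloxymethyl)oxolan-2-one
Product: 10 (3R,5S)-2,2-diethoxy-3-methyl-5-(tert-butyldimethylsilyloxymethyl)oxolane, via O-ethyl lactonium tetrafluoroborate 9 (not isolated)
Conditions: Et3OBF4, CH2Cl2, rt; then NaOEt, EtOH, 0 °C
Reagents that add atoms: triethyloxonium tetrafluoroborate, CC[O+](CC)CC.F[B-](F)(F)F; sodium ethoxide, CC[O-].[Na+]
Why: O-Ethylation of the lactone carbonyl and capture of the lactonium ion by ethoxide should give the cyclic orthoester (lactone acetal).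

Step 6
Reactants: 10 (3R,5S)-2,2-diethoxy-3-methyl-5-(tert-butyldimethylsilyloxymethyl)oxolane; 5 (2E)-2-methylhept-2-en-6-yn-1-ol
Product: 13 (3S,5S)-3-methyl-3-[(3R)-2-methylhept-1-en-6-yn-3-yl]-5-(tert-butyldimethylsilyloxymethyl)oxolan-2-one, via mixed orthoester 11 (not isolated), via allyl ketene acetal 12 (not isolated)
Conditions: EtCO2H (cat.), xylene, 140 °C, EtOH distilled off
Reagents that add atoms: none
Why: In this Johnson–Claisen rearrangement of a lactone orthoester the ring fixes the ketene acetal geometry (methyl cis to the allyl oxygen), the chair transition state with the (E)-alkene substituent equatorial sets C5 relative to C4, and addition to the ring face trans to the silyloxymethyl group sets the absolute configuration of both centres, any minor isomers being diastereomers that can be separated.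

Step 7
Reactants: 13 (3S,5S)-3-methyl-3-[(3R)-2-methylhept-1-en-6-yn-3-yl]-5-(tert-butyldimethylsilyloxymethyl)oxolan-2-one
Product: 15 (3S,5S)-3-[(3R,6Z)-7-iodo-2-methyl-6-(trimethylsilylmethyl)hepta-1,6-dien-3-yl]-3-methyl-5-(tert-butyldimethylsilyloxymethyl)oxolan-2-one, via alkenylcopper 14 (not isolated)
Conditions: Me3SiCH2MgCl, CuBr·SMe2, Et2O/Me2S, −40 to −10 °C; then I2, THF, −40 °C
Reagents that add atoms: (trimethylsilyl)methylmagnesium chloride, C[Si](C)(C)C[Mg]Cl; iodine, II
Why: syn-Carbocupration of the terminal alkyne should put the silylmethyl group on the internal carbon and copper on the terminal one, and iodinolysis with retention then gives the (Z)-iodoalkene, the lactone being inert to the organocopper reagent at low temperature.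

Step 8
Reactants: 16 4-methyl-5,6-dihydro-2H-pyran-2-one
Product: 17 methyl (2Z)-5-bromo-3-methylpent-2-enoate
Conditions: BBr3, CH2Cl2, 0 °C to rt; then MeOH, 0 °C
Reagents that add atoms: boron tribromide, BrB(Br)Br; methanol, CO
Why: Bromide attack at the O–CH2 carbon of the boron-activated lactone followed by methanolysis should give the bromo ester, whose (Z)-geometry is that of the ring alkene.

Step 9
Reactants: 15 (3S,5S)-3-[(3R,6Z)-7-iodo-2-methyl-6-(trimethylsilylmethyl)hepta-1,6-dien-3-yl]-3-methyl-5-(tert-butyldimethylsilyloxymethyl)oxolan-2-one; 17 methyl (2Z)-5-bromo-3-methylpent-2-enoate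
Product: 19 methyl (2Z,6Z,10R)-3,11-dimethyl-10-[(3S,5S)-3-methyl-2-oxo-5-(tert-butyldimethylsilyloxymethyl)oxolan-3-yl]-7-(trimethylsilylmethyl)dodeca-2,6,11-trienoate, via alkylzinc bromide 18 (not isolated)
Conditions: 17, Zn, I2 (cat.), N,N-dimethylacetamide, 70 °C; then 15, PdCl2(dppf) (cat.), THF, 50 °C
Reagents that add atoms: none
Why: Zinc insertion into the primary bromide and Negishi coupling with the iodoalkene should join C9 to C11 with retention of both alkene geometries, the ester, lactone and allylsilane being tolerated.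

Step 10
Reactants: 19 methyl (2Z,6Z,10R)-3,11-dimethyl-10-[(3S,5S)-3-methyl-2-oxo-5-(tert-butyldimethylsilyloxymethyl)oxolan-3-yl]-7-(trimethylsilylmethyl)dodeca-2,6,11-trienoate
Product: 20 (2S,4S,5R,8Z,12Z)-1-(tert-butyldimethylsilyloxy)-4-(hydroxymethyl)-4,12-dimethyl-5-(prop-1-en-2-yl)-8-(trimethylsilylmethyl)tetradeca-8,12-diene-2,14-diol
Conditions: i-Bu2AlH (excess), CH2Cl2, −78 °C to rt; aq. potassium sodium tartrate
Reagents that add atoms: none
Why: Excess i-Bu2AlH should reduce the lactone to the diol (C19 and C2 hydroxyls) and the enoate to the (Z)-allylic alcohol.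

Step 11
Reactants: 20 (2S,4S,5R,8Z,12Z)-1-(tert-butyldimethylsilyloxy)-4-(hydroxymethyl)-4,12-dimethyl-5-(prop-1-en-2-yl)-8-(trimethylsilylmethyl)tetradeca-8,12-diene-2,14-diol
Product: 21 (2S,4S,5R,8Z,12Z)-1-(tert-butyldimethylsilyloxy)-14-(tert-butyldiphenylsilyloxy)-4-(hydroxymethyl)-4,12-dimethyl-5-(prop-1-en-2-yl)-8-(trimethylsilylmethyl)tetradeca-8,12-dien-2-ol
Conditions: t-BuPh2SiCl (1 equiv), imidazole, CH2Cl2, −20 °C
Reagents that add atoms: tert-butyl(chloro)diphenylsilane, CC(C)(C)[Si](Cl)(c1ccccc1)c1ccccc1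
Why: The bulky silyl chloride should react with the unhindered primary allylic hydroxyl much faster than with the neopentyl primary and the secondary hydroxyl.

Step 12
Reactants: 21 (2S,4S,5R,8Z,12Z)-1-(tert-butyldimethylsilyloxy)-14-(tert-butyldiphenylsilyloxy)-4-(hydroxymethyl)-4,12-dimethyl-5-(prop-1-en-2-yl)-8-(trimethylsilylmethyl)tetradeca-8,12-dien-2-ol
Product: 22 (2S,4S,5R,8Z,12Z)-4-(acetoxymethyl)-1-(tert-butyldimethylsilyloxy)-14-(tert-butyldiphenylsilyloxy)-4,12-dimethyl-5-(prop-1-en-2-yl)-8-(trimethylsilylmethyl)tetradeca-8,12-dien-2-ol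
Conditions: AcCl, 2,4,6-collidine, CH2Cl2, −78 °C
Reagents that add atoms: acetyl chloride, CC(=O)Cl
Why: Acetyl chloride with collidine at low temperature should acetylate the primary C19 hydroxyl in preference to the flanked secondary one.

Step 13
Reactants: 22 (2S,4S,5R,8Z,12Z)-4-(acetoxymethyl)-1-(tert-butyldimethylsilyloxy)-14-(tert-butyldiphenylsilyloxy)-4,12-dimethyl-5-(prop-1-en-2-yl)-8-(trimethylsilylmethyl)tetradeca-8,12-dien-2-ol
Product: 23 (2S,4S,5R,8Z,12Z)-4-(acetoxymethyl)-14-(tert-butyldiphenylsilyloxy)-4,12-dimethyl-5-(prop-1-en-2-yl)-8-(trimethylsilylmethyl)tetradeca-8,12-diene-1,2-diol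
Conditions: HF·pyridine, pyridine, THF, 0 °C
Reagents that add atoms: none
Why: Buffered HF·pyridine should remove the primary tert-butyldimethylsilyl ether and leave the tert-butyldiphenylsilyl ether, the acetate and the allylsilane.

Step 14
Reactants: 23 (2S,4S,5R,8Z,12Z)-4-(acetoxymethyl)-14-(tert-butyldiphenylsilyloxy)-4,12-dimethyl-5-(prop-1-en-2-yl)-8-(trimethylsilylmethyl)tetradeca-8,12-diene-1,2-diol
Product: 24 (3S,4R,7Z,11Z)-3-(acetoxymethyl)-13-(tert-butyldiphenylsilyloxy)-3,11-dimethyl-4-(prop-1-en-2-yl)-7-(trimethylsilylmethyl)trideca-7,11-dienal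
Conditions: NaIO4, THF/pH 7 buffer, 0 °C
Reagents that add atoms: none
Why: Periodate cleavage of the terminal 1,2-diol should unveil the C2 aldehyde without touching the alkenes or the allylsilane.

Step 15
Reactants: 24 (3S,4R,7Z,11Z)-3-(acetoxymethyl)-13-(tert-butyldiphenylsilyloxy)-3,11-dimethyl-4-(prop-1-en-2-yl)-7-(trimethylsilylmethyl)trideca-7,11-dienal
Product: 25 (13Z)-19-acetoxy-15-(tert-butyldiphenylsilyloxy)labda-8(17),13-dien-2α-ol
Conditions: MeAlCl2 (2.5 equiv), CH2Cl2, −78 °C; aq. NaHCO3
Reagents that add atoms: none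
Why: Proposed new method: MeAlCl2 activates the C2 aldehyde, the CH2 terminus C1 of the isopropenyl group attacks it (the only sense that gives a tertiary cation), and the C10 cation is taken up at once by C9 of the allylsilane, whose Me3Si group leaves to give the 8(17)-methylene; the closest known reaction types are the Lewis-acid type-2 intramolecular carbonyl-ene/Prins cyclization of 5-methylhex-5-enals and the aldehyde- or acetal-initiated, allylsilane-terminated cation–olefin polycyclization, which have not been joined in this topology, where the second ring forms around the allylic C5–C10 bond. Ring A closes by bond C1–C2 in a 6-endo-trig mode with respect to the C1=C10 alkene (exo to the carbonyl), and ring B closes by bond C9–C10 in a 6-endo-trig cation–olefin mode. At C2 the aluminium-bound oxygen should take the equatorial position of the chair to avoid the syn-axial C19H2OAc group and the incipient axial C20 methyl, which gives the 2α-alcohol. At C10 and C9, antiperiplanar addition across C1=C10 in a chair–chair array with the C6 chain equatorial on ring A should give the trans fusion with axial C20, and the allylsilane geometry (C11 trans to C7) should place the side chain equatorial (9β). The step needs capture of the C10 cation by the allylsilane to outrun proton loss, chloride capture and hydride shift, and attack by C1 to outrun direct attack of the allylsilane on the aldehyde; this is secured by the six-membered intramolecular capture by the most nucleophilic alkene present, by the eight-membered ring that direct allylsilane attack would need, by the non-basic proton-scavenging MeAlCl2 at −78 °C, and by the low nucleophilicity of the C13=C14 alkene with its allylic silyl ether.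

Step 16
Reactants: 25 (13Z)-19-acetoxy-15-(tert-butyldiphenylsilyloxy)labda-8(17),13-dien-2α-ol
Product: 26 (13Z)-19-acetoxy-15-(tert-butyldiphenylsilyloxy)labda-8(17),13-diene-2α,7α-diol
Conditions: SeO2 (cat.), t-BuOOH, CH2Cl2, 0 °C to rt
Reagents that add atoms: tert-butyl hydroperoxide, CC(C)(C)OO (its oxygen is passed on by the SeO2 catalyst)
Why: In this Riley allylic oxidation the ene reaction at the exocyclic C17 terminus removes the axial 7α-hydrogen and the [2,3]-sigmatropic shift should deliver the axial 7α-hydroxyl on the α-face, while the side-chain alkene is deactivated by its allylic silyloxy group as in the ω-oxidation of geranyl derivatives.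

Step 17
Reactants: 26 (13Z)-19-acetoxy-15-(tert-butyldiphenylsilyloxy)labda-8(17),13-diene-2α,7α-diol
Product: 27 (13Z)-19-acetoxylabda-8(17),13-diene-2α,7α,15-triol
Conditions: Bu4NF, AcOH, THF, 0 °C to rt
Reagents that add atoms: none
Why: Fluoride cleavage of the silyl ether buffered with acetic acid should free the C15 alcohol and keep the C19 acetate in place.

Step 18
Reactants: 27 (13Z)-19-acetoxylabda-8(17),13-diene-2α,7α,15-triol
Product: 28 (13Z)-19-acetoxy-2α,7α-dihydroxylabda-8(17),13-dien-15-al
Conditions: TEMPO (cat.), PhI(OAc)2 (1.05 equiv), CH2Cl2, 0 °C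
Reagents that add atoms: none
Why: TEMPO/PhI(OAc)2 should oxidise the primary allylic alcohol much faster than the two secondary alcohols and give the (Z)-enal without isomerisation, as in the oxidation of nerol to neral.

**Compound list**

1 | pent-4-yn-1-ol | C#CCCCO | starting material
2 | ethyl 2-(triphenylphosphoranylidene)propanoate | CCOC(=O)C(C)=P(c1ccccc1)(c1ccccc1)c1ccccc1 | starting material
3 | pent-4-ynal | C#CCCC=O | intermediate
4 | ethyl (2E)-2-methylhept-2-en-6-ynoate | CCOC(=O)/C(C)=C/CCC#C | intermediate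
5 | (2E)-2-methylhept-2-en-6-yn-1-ol | OC/C(C)=C/CCC#C | intermediate
6 | (5S)-5-(hydroxymethyl)oxolan-2-one | O=C1CC[C@@H](CO)O1 | starting material
7 | (5S)-5-(tert-butyldimethylsilyloxymethyl)oxolan-2-one | O=C1CC[C@@H](CO[Si](C)(C)C(C)(C)C)O1 | intermediate
8 | (3R,5S)-3-methyl-5-(tert-butyldimethylsilyloxymethyl)oxolan-2-one | O=C1[C@H](C)C[C@@H](CO[Si](C)(C)C(C)(C)C)O1 | intermediate
9 | O-ethyl lactonium tetrafluoroborate of 8 | CC[O+]=C1[C@H](C)C[C@@H](CO[Si](C)(C)C(C)(C)C)O1.F[B-](F)(F)F | intermediate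
10 | (3R,5S)-2,2-diethoxy-3-methyl-5-(tert-butyldimethylsilyloxymethyl)oxolane | CCOC1(OCC)[C@H](C)C[C@@H](CO[Si](C)(C)C(C)(C)C)O1 | intermediate
11 | mixed orthoester: (3R,5S)-2-ethoxy-3-methyl-2-[(2E)-2-methylhept-2-en-6-ynyloxy]-5-(tert-butyldimethylsilyloxymethyl)oxolane | CCOC1(OC/C(C)=C/CCC#C)[C@H](C)C[C@@H](CO[Si](C)(C)C(C)(C)C)O1 | intermediate
12 | allyl ketene acetal: (2S)-4-methyl-5-[(2E)-2-methylhept-2-en-6-ynyloxy]-2-(tert-butyldimethylsilyloxymethyl)-2,3-dihydrofuran | CC1=C(OC/C(C)=C/CCC#C)O[C@H](CO[Si](C)(C)C(C)(C)C)C1 | intermediate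
13 | (3S,5S)-3-methyl-3-[(3R)-2-methylhept-1-en-6-yn-3-yl]-5-(tert-butyldimethylsilyloxymethyl)oxolan-2-one | C=C(C)[C@@H](CCC#C)[C@]1(C)C[C@@H](CO[Si](C)(C)C(C)(C)C)OC1=O | intermediate
14 | alkenylcopper from syn-addition of Me3SiCH2Cu to 13 (copper on the terminal carbon, cis to CH2SiMe3) | C=C(C)[C@@H](CC/C(C[Si](C)(C)C)=C/[Cu])[C@]1(C)C[C@@H](CO[Si](C)(C)C(C)(C)C)OC1=O | intermediate
15 | (3S,5S)-3-[(3R,6Z)-7-iodo-2-methyl-6-(trimethylsilylmethyl)hepta-1,6-dien-3-yl]-3-methyl-5-(tert-butyldimethylsilyloxymethyl)oxolan-2-one | C=C(C)[C@@H](CC/C(C[Si](C)(C)C)=C/I)[C@]1(C)C[C@@H](CO[Si](C)(C)C(C)(C)C)OC1=O | intermediate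
16 | 4-methyl-5,6-dihydro-2H-pyran-2-one | CC1=CC(=O)OCC1 | starting material
17 | methyl (2Z)-5-bromo-3-methylpent-2-enoate | COC(=O)/C=C(/C)CCBr | intermediate
18 | alkylzinc bromide from 17: bromo[(3Z)-5-methoxy-3-methyl-5-oxopent-3-enyl]zinc | COC(=O)/C=C(/C)CC[Zn]Br | intermediate
19 | methyl (2Z,6Z,10R)-3,11-dimethyl-10-[(3S,5S)-3-methyl-2-oxo-5-(tert-butyldimethylsilyloxymethyl)oxolan-3-yl]-7-(trimethylsilylmethyl)dodeca-2,6,11-trienoate | C=C(C)[C@@H](CC/C(C[Si](C)(C)C)=C/CC/C(C)=C\C(=O)OC)[C@]1(C)C[C@@H](CO[Si](C)(C)C(C)(C)C)OC1=O | intermediate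
20 | (2S,4S,5R,8Z,12Z)-1-(tert-butyldimethylsilyloxy)-4-(hydroxymethyl)-4,12-dimethyl-5-(prop-1-en-2-yl)-8-(trimethylsilylmethyl)tetradeca-8,12-diene-2,14-diol | C=C(C)[C@@H](CC/C(C[Si](C)(C)C)=C/CC/C(C)=C\CO)[C@@](C)(CO)C[C@H](O)CO[Si](C)(C)C(C)(C)C | intermediate
21 | (2S,4S,5R,8Z,12Z)-1-(tert-butyldimethylsilyloxy)-14-(tert-butyldiphenylsilyloxy)-4-(hydroxymethyl)-4,12-dimethyl-5-(prop-1-en-2-yl)-8-(trimethylsilylmethyl)tetradeca-8,12-dien-2-ol | C=C(C)[C@@H](CC/C(C[Si](C)(C)C)=C/CC/C(C)=C\CO[Si](c1ccccc1)(c1ccccc1)C(C)(C)C)[C@@](C)(CO)C[C@H](O)CO[Si](C)(C)C(C)(C)C | intermediate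
22 | (2S,4S,5R,8Z,12Z)-4-(acetoxymethyl)-1-(tert-butyldimethylsilyloxy)-14-(tert-butyldiphenylsilyloxy)-4,12-dimethyl-5-(prop-1-en-2-yl)-8-(trimethylsilylmethyl)tetradeca-8,12-dien-2-ol | C=C(C)[C@@H](CC/C(C[Si](C)(C)C)=C/CC/C(C)=C\CO[Si](c1ccccc1)(c1ccccc1)C(C)(C)C)[C@@](C)(COC(C)=O)C[C@H](O)CO[Si](C)(C)C(C)(C)C | intermediate
23 | (2S,4S,5R,8Z,12Z)-4-(acetoxymethyl)-14-(tert-butyldiphenylsilyloxy)-4,12-dimethyl-5-(prop-1-en-2-yl)-8-(trimethylsilylmethyl)tetradeca-8,12-diene-1,2-diol | C=C(C)[C@@H](CC/C(C[Si](C)(C)C)=C/CC/C(C)=C\CO[Si](c1ccccc1)(c1ccccc1)C(C)(C)C)[C@@](C)(COC(C)=O)C[C@H](O)CO | intermediate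
24 | (3S,4R,7Z,11Z)-3-(acetoxymethyl)-13-(tert-butyldiphenylsilyloxy)-3,11-dimethyl-4-(prop-1-en-2-yl)-7-(trimethylsilylmethyl)trideca-7,11-dienal | C=C(C)[C@@H](CC/C(C[Si](C)(C)C)=C/CC/C(C)=C\CO[Si](c1ccccc1)(c1ccccc1)C(C)(C)C)[C@@](C)(COC(C)=O)CC=O | intermediate
25 | (13Z)-19-acetoxy-15-(tert-butyldiphenylsilyloxy)labda-8(17),13-dien-2α-ol | C=C1CC[C@H]2[C@@](C)(COC(C)=O)C[C@H](O)C[C@]2(C)[C@H]1CC/C(C)=C\CO[Si](c1ccccc1)(c1ccccc1)C(C)(C)C | intermediate
26 | (13Z)-19-acetoxy-15-(tert-butyldiphenylsilyloxy)labda-8(17),13-diene-2α,7α-diol | C=C1[C@H](O)C[C@H]2[C@@](C)(COC(C)=O)C[C@H](O)C[C@]2(C)[C@H]1CC/C(C)=C\CO[Si](c1ccccc1)(c1ccccc1)C(C)(C)C | intermediate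
27 | (13Z)-19-acetoxylabda-8(17),13-diene-2α,7α,15-triol | C=C1[C@H](O)C[C@H]2[C@@](C)(COC(C)=O)C[C@H](O)C[C@]2(C)[C@H]1CC/C(C)=C\CO | intermediate
28 | (13Z)-19-acetoxy-2α,7α-dihydroxylabda-8(17),13-dien-15-al | C=C1[C@H](O)C[C@H]2[C@@](C)(COC(C)=O)C[C@H](O)C[C@]2(C)[C@H]1CC/C(C)=C\C=O | target

**Step count and risks**

Total step count: 18.
Longest linear sequence: 15 steps (from 6 to 28: steps 3–7 and 9–18).

Steps most likely to fail:

1. Step 15 (proposed new method). The C10 cation may be quenched before ring B closes, by proton loss to the aluminium alkoxide in the sense of an ene reaction, by chloride capture or by hydride shift from C2. Ring B may also close on the other face and give the cis-fused decalin. The fallback sets out from 24 and changes the initiator to an alkoxycarbenium ion, as in the established acetal-initiated cation–olefin cyclizations with allylsilane termination. 4-Methoxybenzyl trimethylsilyl ether and Me3SiOSO2CF3 (cat.) in CH2Cl2 at −78 °C should convert 24, through the mixed acetal, into (13Z)-19-acetoxy-15-(tert-butyldiphenylsilyloxy)-2α-(4-methoxybenzyloxy)labda-8(17),13-diene F1, whose cationic intermediate carries no metal alkoxide. DDQ in CH2Cl2/pH 7 buffer should then remove the benzyl group and bring the route back at 25.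

2. Step 7. The silylmethylcopper reagent may add sluggishly or unselectively to the alkyne in the presence of the lactone carbonyl, or the new allylsilane may be lost during iodinolysis. The fallback sets out from 13. Copper-catalysed syn-carboboration (B2pin2, Me3SiCH2I, CuCl, Xantphos, NaOt-Bu, THF, rt) should give the (Z)-alkenyl pinacolboronate F2, with boron on the terminal carbon and the silylmethyl group on the internal one. A Suzuki–Miyaura coupling of this boronate with the alkyl bromide 17 (Pd(OAc)2, P(t-Bu)2Me, KOt-Bu, tert-amyl alcohol, rt) then comes back to the route at 19, without the iodide 15 and the zinc reagent.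

3. Step 16. Chemoselectivity may be lost, with allylic oxidation at C12 or C16 of the side chain competing with C7, or the product may be over-oxidised to the C7 ketone. The fallback sets out from 25 and changes the order, so that the side-chain alkene is conjugated to a carbonyl group and inert toward SeO2. Bu4NF/AcOH should give (13Z)-19-acetoxylabda-8(17),13-diene-2α,15-diol F3, and TEMPO/PhI(OAc)2 should give the 7-deoxy enal (13Z)-19-acetoxy-2α-hydroxylabda-8(17),13-dien-15-al F4. SeO2/t-BuOOH is then applied last to this enal, which comes back to the route at 28.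

Further compounds
F1 | step 15 | (13Z)-19-acetoxy-15-(tert-butyldiphenylsilyloxy)-2α-(4-methoxybenzyloxy)labda-8(17),13-diene | C=C1CC[C@H]2[C@@](C)(COC(C)=O)C[C@H](OCc3ccc(OC)cc3)C[C@]2(C)[C@H]1CC/C(C)=C\CO[Si](c1ccccc1)(c1ccccc1)C(C)(C)C
F2 | step 7 | (3S,5S)-3-methyl-3-[(3R,6Z)-2-methyl-7-(4,4,5,5-tetramethyl-1,3,2-dioxaborolan-2-yl)-6-(trimethylsilylmethyl)hepta-1,6-dien-3-yl]-5-(tert-butyldimethylsilyloxymethyl)oxolan-2-one | C=C(C)[C@@H](CC/C(C[Si](C)(C)C)=C/B1OC(C)(C)C(C)(C)O1)[C@]1(C)C[C@@H](CO[Si](C)(C)C(C)(C)C)OC1=O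
F3 | step 16 | (13Z)-19-acetoxylabda-8(17),13-diene-2α,15-diol | C=C1CC[C@H]2[C@@](C)(COC(C)=O)C[C@H](O)C[C@]2(C)[C@H]1CC/C(C)=C\CO
F4 | step 16 | (13Z)-19-acetoxy-2α-hydroxylabda-8(17),13-dien-15-al | C=C1CC[C@H]2[C@@](C)(COC(C)=O)C[C@H](O)C[C@]2(C)[C@H]1CC/C(C)=C\C=O
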